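Solid substrate in this flask can go two ways, into solution or into the protic impurity, and at the start the second is faster than the first.

solid substrate 0.14 M; solid reagent 0.154 M; protic impurity 0.0420 M; time 20 min
* amount of target and solid product together at 20 min, in percent of the solid substrate charged
* concentration of dissolved substrate in solution at 10 min, in percent of saturation
* the change that raises the amount of target and solid product together at 20 min, in percent of the solid substrate charged most ("none" if none brings more than 2 percentage points) (north-east / north / south-west / north-west / none)
* amount of target and solid product together at 20 min, in percent of the solid substrate charged, after north
- north-east: doubling the dissolution coefficient of step 1, all else as stated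
- north: doubling the dissolution coefficient of step 5, all else as stated
- south-west: doubling the solubility in step 3, all else as stated
- north-west: doubling the solubility in step 5, all else as stated
- percent here means solid substrate units held: one side product counts as two
- what is said of target includes solid product
- solid substrate, solid product, solid reagent is a solid; its amount is given per volume of the solution
- at the start none of the solid reagent is in solution
- at the start none of the solid substrate is in solution
- dissolved substrate means what is dissolved; the solid is not counted in it
- run time (flask): 20 min
    solid reagent ⇌ partner, rate k1*(cs1 - [partner]) while solid is left; crystals form when [partner] > cs1 (cs1 = 0.10 M, k1 = 1.2 min⁻¹)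
    dissolved substrate + partner → target (k2 = 0.39 L mol⁻¹ min⁻¹)
    solid product ⇌ target, rate k3*(cs3 - [target]) while solid is left; crystals form when [target] > cs3 (cs3 = 0.053 M, k3 = 2.2 min⁻¹)
    dissolved substrate + target → side product (k4 = 0.19 L mol⁻¹ min⁻¹)
    solid substrate ⇌ dissolved substrate, rate k5*(cs5 - [dissolved substrate]) while solid is left; crystals form when [dissolved substrate] > cs5 (cs5 = 0.078 M, k5 = 0.22 min⁻¹)
    solid substrate + protic impurity → quenched substrate (k6 = 5.3 L mol⁻¹ min⁻¹)
    partner → decomposed reagent (k7 = 0.062 min⁻¹)

The quench starts at 0.0312 M min⁻¹. Against it stands the dissolution flow, the solubility times the dissolution coefficient, which is what leaves the solid per minute into an empty solution: 0.0172 M min⁻¹. But in this flask the impurity is the limiting reagent of the quench, with less charged than solid substrate. One impurity takes one substrate, so you subtract it as a correction and 0.0980 M remains to dissolve.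

Dissolved substrate then climbs toward a plateau. With partner at its solubility, the coupling uses it at 0.0390 min⁻¹, less than the dissolution coefficient, so this too is a correction. The plateau is the flow over their sum, 0.0663 M, approached with time constant 3.86 min. It lies below the survivors, so I keep solid present and get 78.6% of saturation at the earlier time.

Holding partner at its solubility throughout gives 29.8% target. That is the weak link. Partner is lost at 0.0878 min⁻¹, so the reagent above its solubility lasts 6.15 min, and then partner decays. Its time integral becomes 1.42 M·min, which brings my figure to 21.1%. Ranking the changes by plateau, capped at the survivors, I pick north-west.

The forecast gives 19% for y, lower than my figure, then 74% of saturation, north-west as the best change and 23.5% after north. For its ranking of the changes it argues that “Faster substrate dissolution both saves substrate from quenching and raises the dissolved level”.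

The simulation gives 18.9%, 78.9%, north-west with a gain of 5.3 percentage points, and 21.5% after north, so the forecast stands on all four.

The answer to y moves by 5 points once the charge of solid reagent falls to 0.113 M. Now take the neighbouring flask with 0.17 M of protic impurity, 1.21 equiv. Here solid substrate is the smaller charge, so the subtraction fails and the flow races the quench. Put the impurity at its charge less half the substrate charge, and the solid decays at 0.530 min⁻¹ while the flow leaks out. The reckoned solid lasts 3.16 min, which leaves 61.3% quenched. That neighbouring flask gives target 12.6% and quenched substrate 67.5%.

All constants were set for the occasion.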